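**Plan**

- Labels: C1 is the stereocentre and C2–C3 the chain. Ring A is the 4-methoxyphenyl group on C1; ring B is the central ring (B1 on C1, methoxy on B2 and B6, styryl on B4); ring C is the 4-hydroxy-2-methoxyphenyl group on C3; ring D is the stilbene phenol.
- Cuts, in retrosynthetic order: the two phenol protecting groups; the B4–vinyl bond (Heck); the C2=C3 unsaturation is restored; B1–C1 and O–B2 together (aryne plus chiral allylic methyl ether); then O–CH3, the carbinol C3–H, and C1=C2 (Claisen–Schmidt).
- Enabling feature: on ring B the carbon carrying C1 (B1) and a carbon carrying a methoxy oxygen (B2) are neighbours. That oxygen, with its methyl group, can therefore be the oxygen of an allylic methyl ether that arylates an aryne at B2 and then passes its allyl group, through the ring A terminus C1, to the aryl anion at B1.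
- Forward: fragment 1 (ring A–C1=C2–C3(OMe)–ring C ether, four steps) and fragment 2 (ring B aryne precursor, two steps) are joined in step 7. The chain is then saturated, ring D is attached at B4 and both phenols are released. No ring is formed anywhere in the route.
- Stereochemistry: the C3 carbinol centre is set by CBS reduction and relayed suprafacially to C1 in step 7, after which C3 is no longer stereogenic. The stilbene E geometry comes from the Heck reaction.

Key step: step 7

Remark: in the CBS reduction the ortho-methoxyaryl group of the enone is taken as the larger carbonyl substituent, so the (S)-catalyst is expected to give the (R)-carbinol; if the sense proved opposite, the (R)-catalyst would be used with no other change.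

**Route**

Step 1
Reactants: 1 1-(4-hydroxy-2-methoxyphenyl)ethanone; 2 4-methoxybenzaldehyde
Product: 3 (E)-1-(4-hydroxy-2-methoxyphenyl)-3-(4-methoxyphenyl)prop-2-en-1-one
Conditions: KOH (50% aq.), EtOH, rt; then HCl (aq.)
Reagents that add atoms: none
Why: Claisen–Schmidt (crossed aldol) condensation: excess hydroxide enolises the methyl ketone even as its phenoxide, the non-enolisable aldehyde is the only acceptor, and E1cB loss of water gives the conjugated E-enone as the thermodynamic product.

Step 2
Reactants: 3 (E)-1-(4-hydroxy-2-methoxyphenyl)-3-(4-methoxyphenyl)prop-2-en-1-one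
Product: 4 3-methoxy-4-[(E)-3-(4-methoxyphenyl)prop-2-enoyl]phenyl 4-methylbenzenesulfonate
Conditions: TsCl, Et3N, DMAP (cat.), CH2Cl2, 0 °C to rt
Reagents that add atoms: 4-methylbenzenesulfonyl chloride, Cc1ccc(S(=O)(=O)Cl)cc1
Why: Sulfonylation of the phenol (tosylation) under amine base: the sulfonate has no Lewis-basic sp3 oxygen to compete for the aryne in step 7, is inert to fluoride, hydride, diimide and the palladium catalyst used later, makes the C3 position less prone to ionise, and is removable by hydroxide at the end.

Step 3
Reactants: 4 3-methoxy-4-[(E)-3-(4-methoxyphenyl)prop-2-enoyl]phenyl 4-methylbenzenesulfonate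
Product: 5 4-[(1R,2E)-1-hydroxy-3-(4-methoxyphenyl)prop-2-en-1-yl]-3-methoxyphenyl 4-methylbenzenesulfonate
Conditions: (S)-Me-CBS oxazaborolidine (20 mol%), catecholborane, toluene, −78 °C; then MeOH, aqueous work-up
Reagents that add atoms: none
Why: Corey–Bakshi–Shibata reduction: the ketone binds to the oxazaborolidine boron anti to its larger ortho-methoxyaryl group and receives hydride from the coordinated borane on one face only, which should set the (R)-carbinol centre, while catecholborane at low temperature leaves the alkene untouched.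

Step 4
Reactants: 5 4-[(1R,2E)-1-hydroxy-3-(4-methoxyphenyl)prop-2-en-1-yl]-3-methoxyphenyl 4-methylbenzenesulfonate
Product: 6 3-methoxy-4-[(1R,2E)-1-methoxy-3-(4-methoxyphenyl)prop-2-en-1-yl]phenyl 4-methylbenzenesulfonate
Conditions: NaH, MeI, THF/DMF, 0 °C; chromatography on Et3N-deactivated silica, storage cold
Reagents that add atoms: iodomethane, CI
Why: Williamson ether synthesis: the sodium alkoxide is methylated on oxygen without touching the C3–O bond, so the configuration is retained, and the basic medium avoids the acid-promoted ionisation to which a 1,3-diarylallyl ether is prone.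

Step 5
Reactants: 7 4-chloro-2-methoxyphenol
Product: 8 2-bromo-4-chloro-6-methoxyphenol
Conditions: NBS, MeCN, 0 °C to rt
Reagents that add atoms: N-bromosuccinimide, O=C1CCC(=O)N1Br
Why: Electrophilic aromatic bromination: the hydroxyl group is the strongest activator and, its para position being blocked by chlorine, directs bromine to its single free ortho carbon.

Step 6
Reactants: 8 2-bromo-4-chloro-6-methoxyphenol
Product: 11 4-chloro-2-methoxy-6-(trimethylsilyl)phenyl trifluoromethanesulfonate, via aryl trimethylsilyl ether 9 (not isolated), via lithium 2-silylphenoxide 10 (not isolated)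
Conditions: HMDS, THF, reflux, then evaporation; n-BuLi, THF, −100 °C; Tf2O, −100 °C to rt
Reagents that add atoms: hexamethyldisilazane, C[Si](C)(C)N[Si](C)(C)C; trifluoromethanesulfonic anhydride, O=S(=O)(OS(=O)(=O)C(F)(F)F)C(F)(F)F
Why: One-pot O-silylation, bromine–lithium exchange, retro-Brook (1,3 O-to-C) silyl migration and triflation of the resulting phenoxide, the standard entry to ortho-silylaryl triflates; the aryl chloride does not exchange with n-BuLi at this temperature and the bromine position fixes where silicon ends up.

Step 7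
Reactants: 6 3-methoxy-4-[(1R,2E)-1-methoxy-3-(4-methoxyphenyl)prop-2-en-1-yl]phenyl 4-methylbenzenesulfonate; 11 4-chloro-2-methoxy-6-(trimethylsilyl)phenyl trifluoromethanesulfonate
Product: 14 4-[(1E,3S)-3-(4-chloro-2,6-dimethoxyphenyl)-3-(4-methoxyphenyl)prop-1-en-1-yl]-3-methoxyphenyl 4-methylbenzenesulfonate, via aryne 12 (not isolated), via oxonium zwitterion 13 (not isolated)
Conditions: tetrabutylammonium difluorotriphenylsilicate (Bu4N+ Ph3SiF2−, 2 equiv), toluene, 50 °C, slow addition of 11 (1.5 equiv) to 6
Reagents that add atoms: none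
Why: Proposed new method: fluoride from the silicate removes the silyl group of 11 and triflate leaves, giving aryne 12, whose methoxy group polarises the strained triple bond so that the ether oxygen of 6 adds at the carbon remote from it (B2) and the aryl anion of zwitterion 13 sits at B1 between the two oxygen-bearing carbons; that anion then bonds to the allyl terminus bearing ring A through a six-membered (3,3) array while the O–C3 bond breaks, which leaves the O-methyl group on B2 as the second methoxy group. The closest known reactions are the aryne aza-Claisen rearrangement of tertiary allylamines, where an N-aryl ammonium with an ortho aryl anion collapses in the same way, and the aromatic Claisen rearrangement. No ring is closed, the six-membered array existing only in the transition state. The new stereocentre C1 is controlled by the C3 centre of 6: bond making and bond breaking take place on the same face of the E-allyl unit, and with ring C pseudo-equatorial (allylic 1,3-strain keeps the C3 hydrogen inside) the (R)-ether should give the (S)-configured E-alkene. The step needs O-arylation at B2 only, secured by the methoxy group next to the aryne; preference of the ether oxygen over the styrene-type double bond, favoured by slow release of the aryne into a concentrated toluene solution of 6 that offers no acidic C–H to quench the aryl anion; and a concerted shift and not an ion pair, which the electron-withdrawing tosylate on ring C supports by making a cation at C3 less accessible. Ether addition to arynes is reversible and unproductive when the zwitterion has no exit, so the irreversible intramolecular shift is what should pull this weak nucleophile through.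

Step 8
Reactants: 14 4-[(1E,3S)-3-(4-chloro-2,6-dimethoxyphenyl)-3-(4-methoxyphenyl)prop-1-en-1-yl]-3-methoxyphenyl 4-methylbenzenesulfonate
Product: 15 4-[(3S)-3-(4-chloro-2,6-dimethoxyphenyl)-3-(4-methoxyphenyl)propyl]-3-methoxyphenyl 4-methylbenzenesulfonate
Conditions: TsNHNH2 (excess, in portions), NaOAc, THF/H2O, reflux
Reagents that add atoms: none
Why: Diimide reduction: diimide generated from the sulfonyl hydrazide transfers two hydrogens to the only C=C bond in a concerted syn fashion and leaves the aryl chloride, the sulfonate and the C1 stereocentre untouched, which a palladium-catalysed hydrogenation would not guarantee for the chloride.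

Step 9
Reactants: 15 4-[(3S)-3-(4-chloro-2,6-dimethoxyphenyl)-3-(4-methoxyphenyl)propyl]-3-methoxyphenyl 4-methylbenzenesulfonate; 16 4-ethenylphenyl acetate (4-acetoxystyrene)
Product: 17 4-[(E)-2-{3,5-dimethoxy-4-[(1S)-1-(4-methoxyphenyl)-3-{2-methoxy-4-[(4-methylbenzenesulfonyl)oxy]phenyl}propyl]phenyl}ethenyl]phenyl acetate
Conditions: Pd[P(t-Bu)3]2 (cat.), Cy2NMe, 1,4-dioxane, 100 °C
Reagents that add atoms: none
Why: Mizoroki–Heck reaction: the bulky electron-rich phosphine lets zerovalent palladium insert into the unhindered aryl chloride but not into the aryl tosylate, and syn insertion of the styrene followed by syn β-hydride elimination gives the E-stilbene.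

Step 10
Reactants: 17 4-[(E)-2-{3,5-dimethoxy-4-[(1S)-1-(4-methoxyphenyl)-3-{2-methoxy-4-[(4-methylbenzenesulfonyl)oxy]phenyl}propyl]phenyl}ethenyl]phenyl acetate
Product: 18 4-[(3S)-3-{4-[(E)-2-(4-hydroxyphenyl)ethenyl]-2,6-dimethoxyphenyl}-3-(4-methoxyphenyl)propyl]-3-methoxyphenol
Conditions: KOH, MeOH/THF/H2O, 60 °C, argon; then HCl (aq.) to pH 5
Reagents that add atoms: none
Why: Saponification: hydroxide cleaves the aryl acetate by acyl substitution and the aryl tosylate by attack at sulfur, while the methyl ethers, the E-alkene and the non-acidic diarylmethine C1–H are unaffected.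

**Compound list**

1 | 1-(4-hydroxy-2-methoxyphenyl)ethanone | COc1cc(O)ccc1C(C)=O | starting material
2 | 4-methoxybenzaldehyde | COc1ccc(C=O)cc1 | starting material
3 | (E)-1-(4-hydroxy-2-methoxyphenyl)-3-(4-methoxyphenyl)prop-2-en-1-one | COc1ccc(/C=C/C(=O)c2ccc(O)cc2OC)cc1 | intermediate
4 | 3-methoxy-4-[(E)-3-(4-methoxyphenyl)prop-2-enoyl]phenyl 4-methylbenzenesulfonate | COc1ccc(/C=C/C(=O)c2ccc(OS(=O)(=O)c3ccc(C)cc3)cc2OC)cc1 | intermediate
5 | 4-[(1R,2E)-1-hydroxy-3-(4-methoxyphenyl)prop-2-en-1-yl]-3-methoxyphenyl 4-methylbenzenesulfonate | COc1ccc(/C=C/[C@@H](O)c2ccc(OS(=O)(=O)c3ccc(C)cc3)cc2OC)cc1 | intermediate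
6 | 3-methoxy-4-[(1R,2E)-1-methoxy-3-(4-methoxyphenyl)prop-2-en-1-yl]phenyl 4-methylbenzenesulfonate | COc1ccc(/C=C/[C@@H](OC)c2ccc(OS(=O)(=O)c3ccc(C)cc3)cc2OC)cc1 | intermediate
7 | 4-chloro-2-methoxyphenol | COc1cc(Cl)ccc1O | starting material
8 | 2-bromo-4-chloro-6-methoxyphenol | COc1cc(Cl)cc(Br)c1O | intermediate
9 | (2-bromo-4-chloro-6-methoxyphenoxy)trimethylsilane | COc1cc(Cl)cc(Br)c1O[Si](C)(C)C | intermediate (not isolated)
10 | lithium 4-chloro-2-methoxy-6-(trimethylsilyl)phenoxide | COc1cc(Cl)cc([Si](C)(C)C)c1[O-].[Li+] | intermediate (not isolated)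
11 | 4-chloro-2-methoxy-6-(trimethylsilyl)phenyl trifluoromethanesulfonate | COc1cc(Cl)cc([Si](C)(C)C)c1OS(=O)(=O)C(F)(F)F | intermediate
12 | 5-chloro-3-methoxy-1,2-didehydrobenzene (5-chloro-3-methoxybenzyne) | COC1=CC(Cl)=CC#C1 | intermediate (not isolated)
13 | oxonium zwitterion: the ether oxygen of 6 (still bearing its methyl group and the (R)-configured allyl group) bonded to B2 of the 5-chloro-3-methoxyphenyl ring, carbanion at B1 between the two oxygen-bearing carbons | COc1ccc(/C=C/[C@@H]([O+](C)c2cc(Cl)cc(OC)[c-]2)c2ccc(OS(=O)(=O)c3ccc(C)cc3)cc2OC)cc1 | intermediate (not isolated)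
14 | 4-[(1E,3S)-3-(4-chloro-2,6-dimethoxyphenyl)-3-(4-methoxyphenyl)prop-1-en-1-yl]-3-methoxyphenyl 4-methylbenzenesulfonate | COc1ccc([C@H](/C=C/c2ccc(OS(=O)(=O)c3ccc(C)cc3)cc2OC)c2c(OC)cc(Cl)cc2OC)cc1 | intermediate
15 | 4-[(3S)-3-(4-chloro-2,6-dimethoxyphenyl)-3-(4-methoxyphenyl)propyl]-3-methoxyphenyl 4-methylbenzenesulfonate | COc1ccc([C@H](CCc2ccc(OS(=O)(=O)c3ccc(C)cc3)cc2OC)c2c(OC)cc(Cl)cc2OC)cc1 | intermediate
16 | 4-ethenylphenyl acetate (4-acetoxystyrene) | CC(=O)Oc1ccc(C=C)cc1 | starting material
17 | 4-[(E)-2-{3,5-dimethoxy-4-[(1S)-1-(4-methoxyphenyl)-3-{2-methoxy-4-[(4-methylbenzenesulfonyl)oxy]phenyl}propyl]phenyl}ethenyl]phenyl acetate | COc1ccc([C@H](CCc2ccc(OS(=O)(=O)c3ccc(C)cc3)cc2OC)c2c(OC)cc(/C=C/c3ccc(OC(C)=O)cc3)cc2OC)cc1 | intermediate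
18 | 4-[(3S)-3-{4-[(E)-2-(4-hydroxyphenyl)ethenyl]-2,6-dimethoxyphenyl}-3-(4-methoxyphenyl)propyl]-3-methoxyphenol | COc1ccc([C@H](CCc2ccc(O)cc2OC)c2c(OC)cc(/C=C/c3ccc(O)cc3)cc2OC)cc1 | target

**Count**

Total steps: 10. Longest linear sequence: 8 steps (steps 1–4 and 7–10); the aryne precursor branch (steps 5–6) joins at step 7.

**Steps most likely to fail**

Step 7 (Proposed new method). The ether oxygen may lose the competition for the aryne to the styrene-type double bond. The oxonium may also dissociate to an ion pair, or pass through proton transfer to an oxonium ylide, with loss of regiochemistry or of chirality transfer. The fallback uses known chemistry, a copper-mediated anti-SN2' arylation of an allylic picolinate, and sets out from enone 4. Reduction of 4 with the (R)-Me-CBS oxazaborolidine and catecholborane should give the (S)-configured allylic alcohol F1. Esterification with picolinic acid (DCC, DMAP, CH2Cl2) gives the picolinate F2. Commercial 1-chloro-3,5-dimethoxybenzene F3 is lithiated between its methoxy groups (n-BuLi, THF) and transmetalated with MgBr2 to (4-chloro-2,6-dimethoxyphenyl)magnesium bromide F4. The arylcopper reagent from F4 and CuBr·SMe2 is added to F2 in THF at −40 °C. Attack at the ring A terminus anti to the chelating leaving group should give 14, where the route is rejoined.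

Step 3. Facial discrimination may be poor because both carbonyl substituents are flat sp2 groups, and conjugate reduction or hydroboration may compete. The fallback replaces catalyst control by kinetic resolution and sets out from enone 4. Luche reduction (NaBH4, CeCl3·7H2O, MeOH, 0 °C) gives the racemic allylic alcohol F5. Sharpless kinetic resolution (Ti(OiPr)4, D-(−)-diisopropyl tartrate, t-BuOOH, 4 Å molecular sieves, CH2Cl2, −20 °C) should epoxidise the (S)-enantiomer to the epoxy alcohol F6 and leave the (R)-enantiomer, which is 5, where the route is rejoined.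

Step 9. Oxidative addition of the aryl chloride may be slow at the temperature at which 4-acetoxystyrene begins to polymerise, and the acetate may be lost. The fallback is a Suzuki–Miyaura coupling with a preformed E-alkenylboronate and sets out from 15 and 16. Cross-metathesis of 16 with vinylboronic acid pinacol ester (second-generation Grubbs catalyst, CH2Cl2, 40 °C) gives the E-styrylboronate F7. Coupling of F7 with 15 (Pd(OAc)2, SPhos, CsF, 1,4-dioxane, 80 °C) should give 17, where the route is rejoined.

**Further compounds**

F1 | step 7 | 4-[(1S,2E)-1-hydroxy-3-(4-methoxyphenyl)prop-2-en-1-yl]-3-methoxyphenyl 4-methylbenzenesulfonate | COc1ccc(/C=C/[C@H](O)c2ccc(OS(=O)(=O)c3ccc(C)cc3)cc2OC)cc1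
F2 | step 7 | (1S,2E)-1-{2-methoxy-4-[(4-methylbenzenesulfonyl)oxy]phenyl}-3-(4-methoxyphenyl)prop-2-en-1-yl pyridine-2-carboxylate | COc1ccc(/C=C/[C@H](OC(=O)c2ccccn2)c2ccc(OS(=O)(=O)c3ccc(C)cc3)cc2OC)cc1
F3 | step 7 | 1-chloro-3,5-dimethoxybenzene | COc1cc(Cl)cc(OC)c1
F4 | step 7 | (4-chloro-2,6-dimethoxyphenyl)magnesium bromide | COc1cc(Cl)cc(OC)c1[Mg]Br
F5 | step 3 | racemic 4-[(2E)-1-hydroxy-3-(4-methoxyphenyl)prop-2-en-1-yl]-3-methoxyphenyl 4-methylbenzenesulfonate | COc1ccc(/C=C/C(O)c2ccc(OS(=O)(=O)c3ccc(C)cc3)cc2OC)cc1
F6 | step 3 | 4-{(R)-hydroxy[(2R,3R)-3-(4-methoxyphenyl)oxiran-2-yl]methyl}-3-methoxyphenyl 4-methylbenzenesulfonate | COc1ccc([C@H]2O[C@@H]2[C@H](O)c2ccc(OS(=O)(=O)c3ccc(C)cc3)cc2OC)cc1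
F7 | step 9 | 4-[(E)-2-(4,4,5,5-tetramethyl-1,3,2-dioxaborolan-2-yl)ethenyl]phenyl acetate | CC(=O)Oc1ccc(/C=C/B2OC(C)(C)C(C)(C)O2)cc1
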